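The pitfall is to give Q one time constant: Q starts at 0.20 M, higher than Km at 0.070 M, so the rate law flattens and Q falls almost in a straight line before it reaches a pseudo-first-order tail.

| setting | teal | red | green |
|---|---|---|---|
| Q | 0.20 M | 0.20 M | 0.20 M |
| Z | 0.05 mol% | 0.05 mol% | 0.05 mol% |
| temperature | 37 °C | 45 °C | 53 °C |
| time | 2.0 h | 2.0 h | 2.0 h |

    Q + Z → J + Z, rate k1*[Q]*[Z]/(1 + ([Q]/Km1)) (Km1 = 0.070 M, k1 = 7.1 /M/s, Ea1 = 49.0 kJ/mol)
    Z → G (k2 = 3.7 × 10⁻⁷ /s, Ea2 = 198 kJ/mol)
    J → D (k3 = 3.8 × 10⁻⁵ /s, Ea3 = 105 kJ/mol)
    (constants at 37 °C)

- all constants are for 37 °C and move with temperature by the activation energies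

1. which of the two there is more of at the end, teal (D / J)
2. which of the two there is more of at the end, red (D / J)
3. which of the two there is more of at the end, green (D / J)
4. J at the end, in percent of the Q charged, teal
5. J at the end, in percent of the Q charged, red
6. J at the end, in percent of the Q charged, green

A reckoning by hand, on teal:

1. Main step alone. Z stands at 1.00 × 10⁻⁴ M. Integrating the rate law gives s·g − ln x = b, where x is the fraction of Q left and g the fraction gone. Here s is the starting [Q] over Km, 2.86, and b is the turnover budget, the rate constant of the main step times [Z] times the time, 5.11. The saturated stretch costs up to s, and the remainder buys powers of ten: 0.978 of them, so x is about 10.5 %. Putting g back twice gives 7.77 %, then 8.40 %. J stands at 91.6 %.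

2. Add J → D. Half of the J is made once 1.92 of b is spent, at 0.752 h. The typical J is therefore 1.25 h old, younger than its half-life of 5.07 h. The estimate for teal puts J at 77.2 % and D at 14.4 %, less than J.

3. Add Z → G. By the end about 0.266 % of Z is lost, which takes hardly any of b, so the number stays.

4. The hand reckoning stops at teal. In red and green, J → D has the higher activation energy, 105 kJ/mol against 49.0 kJ/mol, so heating speeds the loss of J faster than its making.

The forecast gives J at 78 %, 59 % and 20.5 %, with J, J and D ahead in teal, red and green. Its ground is that “The yield of J is therefore set mainly by its follow-on loss to D”. For teal, the reckoning above stands 0.80 percentage points below it.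

The simulation gives J at 78.2 %, 58.8 % and 20.4 %, against D at 13.5 %, 40.7 % and 79.6 %, so J, J and D lead. The forecast holds in every answer.

In teal, half of the making of J is done by 0.753 h, where the budget put it at 0.752 h, which leaves a span of 1.25 h against a half-life of J of 5.1 h. At 0.753 h teal makes J 9.14 times faster than it uses J up, and at the end still 1.61 times faster, so J is still rising when teal stops.

The neighbour flask is teal with 0.03 mol% of Z, so its budget shrinks to 3.07. A rest of 33.3 % costs 3.00, and near there x moves by the difference over s + 3, which gives 32.1 % of Q left. The simulation of this neighbour flask leaves 32 % of Q, with J at 58.7 % and D at 9.02 %.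

The numbers were chosen freely; the result is computed.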